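**Plan**
1. Ring locants: C1 = ring carbonyl carbon, C2–C8 around the ring, O9 = lactone ring oxygen; side-chain carbons are primed. Retrosynthesis cuts the C7–O ester (side chain), then the O9–C8 bond by excising O9, then C4=C5 (after removing the C4/C5 oxygens), then C2–C3 and C7–C8 (aldols); this leaves pentan-3-one and two methacroleins.
2. Enabling feature: O9 lies between acyl C1 and the methyl-bearing methine C8, and C1 is flanked by two secondary carbons (C2, C8). The nine-membered lactone is therefore a cyclooctanone (C1–C8) with one oxygen inserted.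
3. Forward order: aldol (C7–C8), C6 by hydroboration, aldol (C2–C3), ring-closing metathesis to the eight-membered carbocycle, trans-4,5-diol (held in a temporary dioxolane), oxygen insertion to the nine-membered lactone, esterification at O7, deprotection, alkyne semihydrogenation.
4. Stereochemistry: C8/C7 from a chiral boron enolate; C6 from silyloxy-directed catalysed hydroboration; C2/C3 from the C8 stereocentre in a titanium aldol; C5 from hydroxyl-directed epoxidation; C4 from invertive epoxide opening; O9–C8 by retentive migration; C4' from asymmetric alkynylation; the (Z)-alkene from the alkyne.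

Key step: step 12

Remark on the chemistry: the free 4- and 5-hydroxyls of the target are γ/δ to the lactone carbonyl; the target is assumed to be stable under neutral conditions, so base is avoided after the ring expansion and the last step is neutral.

**Step 1**
Reactants: 1 pentan-3-one; 2 2-methylprop-2-enal (methacrolein)
Product: 5 (4S,5S)-5-hydroxy-4,6-dimethylhept-6-en-3-one, via Z-enol borinate 3 (not isolated), via boron aldolate 4 (not isolated)
Conditions: (−)-Ipc2BOTf, iPr2NEt, CH2Cl2, −78 °C; 2, −78 to −20 °C; then H2O2, MeOH, pH 7 buffer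
Reagents that add atoms: none
Why: Diisopinocampheylboron-mediated aldol, in which the (Z)-enol borinate 3 reacts through a closed chair transition state to give the syn adduct and the isopinocampheyl ligands select the aldehyde face, setting C8 and C7 (the antipodal reagent would give the enantiomer).

**Step 2**
Reactants: 5
Product: 6 (4S,5S)-5-[(tert-butyldimethylsilyl)oxy]-4,6-dimethylhept-6-en-3-one
Conditions: TBSOTf, 2,6-lutidine, CH2Cl2, −78 °C
Reagents that add atoms: tert-butyldimethylsilyl trifluoromethanesulfonate, CC(C)(C)[Si](C)(C)OS(=O)(=O)C(F)(F)F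
Why: Silylation of a secondary alcohol with a silyl triflate gives the bulky ether that directs step 3, is the non-chelating β-substituent in step 6 and is the electron-releasing group next to C8 in step 12.

**Step 3**
Reactants: 6
Product: 8 (4S,5R,6S)-5-[(tert-butyldimethylsilyl)oxy]-7-hydroxy-4,6-dimethylheptan-3-one, via catechol boronate 7 (not isolated)
Conditions: catecholborane, RhCl(PPh3)3 (cat.), THF, 20 °C; then H2O2, pH 7 buffer, EtOH, 0 °C
Reagents that add atoms: hydrogen peroxide, OO
Why: Rhodium-catalysed hydroboration of the 1,1-disubstituted alkene puts boron on the terminal carbon and hydrogen on C6, with the C6 methyl syn to the allylic silyloxy group, is chemoselective for the alkene over the ketone, and oxidation of 7 with retention completes the all-syn C6–C7–C8 triad.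

**Step 4**
Reactants: 8
Product: 9 (2R,3R,4S)-3-[(tert-butyldimethylsilyl)oxy]-2,4-dimethyl-5-oxoheptanal
Conditions: TEMPO (cat.), PhI(OAc)2, CH2Cl2, 20 °C
Reagents that add atoms: none
Why: Nitroxyl-catalysed oxidation of the primary alcohol stops at the aldehyde and is non-basic, so C6 should not epimerise and the ketone and silyl ether are untouched.

**Step 5**
Reactants: 9
Product: 10 (4S,5R,6S)-5-[(tert-butyldimethylsilyl)oxy]-4,6-dimethyloct-7-en-3-one
Conditions: Ph3P=CH2 (from Ph3PCH3Br, KHMDS; 1.05 equiv), THF, −78 to 0 °C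
Reagents that add atoms: methylenetriphenylphosphorane, C=P(c1ccccc1)(c1ccccc1)c1ccccc1
Why: Wittig methylenation with one equivalent of unstabilised ylide at low temperature is chemoselective for the aldehyde over the α-branched ketone and provides the vinyl group (C5) for the metathesis.

**Step 6**
Reactants: 10; 2 methacrolein
Product: 12 (3R,4R,6S,7R,8S)-7-[(tert-butyldimethylsilyl)oxy]-3-hydroxy-2,4,6,8-tetramethyldeca-1,9-dien-5-one, via titanium enolate 11 (not isolated)
Conditions: TiCl4, iPr2NEt, CH2Cl2, −78 °C; then 2, −78 °C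
Reagents that add atoms: none
Why: Titanium-enolate aldol, in which soft enolisation at the ethyl CH2 gives (Z)-enolate 11 that adds through a closed chair transition state (syn C2/C3) on the face dictated by the α-stereocentre C8 in its allylic-strain-minimised conformer, so the C2 and C8 methyls end up 1,3-syn.

**Step 7**
Reactants: 12
Product: 13 (2R,3R,4Z,6S,7R,8S)-7-[(tert-butyldimethylsilyl)oxy]-3-hydroxy-2,4,6,8-tetramethylcyclooct-4-en-1-one
Conditions: second-generation Grubbs catalyst RuCl2(=CHPh)(H2IMes)(PCy3) (cat.), toluene (high dilution), 80 °C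
Reagents that add atoms: none
Why: Ring-closing metathesis of the vinyl and isopropenyl termini forms C4=C5 and the eight-membered carbocycle, which can hold only the (Z)-alkene; closure is favoured by a substituent on every chain atom (Thorpe–Ingold-type preorganisation) and driven by loss of ethylene.

**Step 8**
Reactants: 13
Product: 14 (2R,3R,4R,5S,6S,7R,8S)-7-[(tert-butyldimethylsilyl)oxy]-4,5-epoxy-3-hydroxy-2,4,6,8-tetramethylcyclooctan-1-one
Conditions: VO(acac)2 (cat.), t-BuOOH, CH2Cl2, 0 °C
Reagents that add atoms: tert-butyl hydroperoxide, CC(C)(C)OO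
Why: Vanadium-catalysed hydroxyl-directed epoxidation, in which the C3 allylic alcohol delivers oxygen to the alkene face syn to itself (also the face anti to the C6 methyl), setting C5 and placing the epoxide for invertive opening at C4; an alkyl hydroperoxide does not oxidise the ketone.

**Step 9**
Reactants: 14
Product: 15 (2R,3R,4S,5S,6S,7R,8S)-3-acetoxy-7-[(tert-butyldimethylsilyl)oxy]-4,5-epoxy-2,4,6,8-tetramethylcyclooctan-1-one
Conditions: Ac2O, DMAP (cat.), pyridine, CH2Cl2, 0 °C
Reagents that add atoms: acetic anhydride, CC(=O)OC(C)=O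
Why: Nucleophile-catalysed acetylation of the only free hydroxyl installs the C3 acetate of the target before the C4/C5 hydroxyls exist, so three hydroxyls never need to be differentiated.

**Step 10**
Reactants: 15
Product: 16 (2R,3R,4R,5S,6S,7R,8S)-3-acetoxy-7-[(tert-butyldimethylsilyl)oxy]-4,5-dihydroxy-2,4,6,8-tetramethylcyclooctan-1-one
Conditions: HClO4 (cat., aq.), THF–H2O, 0 °C
Reagents that add atoms: water, O
Why: Acid-catalysed epoxide hydrolysis, in which water (or the transannular C1 carbonyl oxygen, which leads to the same product through its hemiketal) attacks the tertiary C4 with inversion, giving the C4 alcohol anti to the retained C5 oxygen.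

**Step 11**
Reactants: 16
Product: 17 4,5-O-isopropylidene derivative of 16: (2R,3R,4R,5S,6S,7R,8S)-3-acetoxy-7-[(tert-butyldimethylsilyl)oxy]-4,5-(isopropylidenedioxy)-2,4,6,8-tetramethylcyclooctan-1-one
Conditions: 2-methoxypropene, PPTS (cat.), CH2Cl2, 0 °C
Reagents that add atoms: 2-methoxypropene, COC(C)=C
Why: Acid-catalysed ketalisation with an enol ether ties the trans-4,5-diol into a dioxolane, which keeps both hydroxyls away from the C1 carbonyl (no hemiketal now, no translactonisation later).

**Step 12**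
Reactants: 17
Product: 19 nine-membered lactone (2R,3R,4R,5S,6S,7R,8S)-3-acetoxy-7-[(tert-butyldimethylsilyl)oxy]-4,5-(isopropylidenedioxy)-2,4,6,8-tetramethyloctan-8-olide, via Criegee adduct 18 (not isolated)
Conditions: CF3CO3H [from (CF3CO)2O and urea·H2O2], Na2HPO4, CH2Cl2, 0 °C
Reagents that add atoms: trifluoroperacetic acid, OOC(=O)C(F)(F)F
Why: Trifluoroperacetic acid adds to the C1 carbonyl to give Criegee adduct 18, and C8 then migrates from C1 to the proximal peroxide oxygen with loss of trifluoroacetate, so the O9–C8 bond is made in the same event that expands the carbocycle (Baeyer–Villiger oxidation; closest known type: peracid oxidation of 2-alkylcyclooctanones to nine-membered lactones). The nine-membered ring is thus closed by a 1,2-shift inside an existing ring (one-atom ring expansion) and not by end-to-end cyclisation, which avoids the entropic and transannular cost of a medium-ring lactonisation. No new stereocentre is formed; C8 migrates suprafacially with retention, so the configuration set in step 1 becomes that of the O-bearing methine. The step needs regioselection between the two secondary α-carbons C8 and C2: the C3 acetoxy group (and the ketal oxygen on C4) withdraw electron density from the C2 side, whereas C8 is flanked only by the silyloxy-bearing C7, so the electron-richer C8–C1 bond should migrate; because the two β-oxygens differ only in their protecting groups, this bias can be strengthened or inverted by exchanging them. It also needs chemoselectivity, which is secured because 17 has no alkene or free hydroxyl and the phosphate buffer protects the silyl ether and the ketal.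

**Step 13**
Reactants: 19
Product: 20 (2R,3R,4R,5S,6R,7R,8S)-3-acetoxy-7-hydroxy-4,5-(isopropylidenedioxy)-2,4,6,8-tetramethyloctan-8-olide
Conditions: HF·pyridine, pyridine, THF, 0 to 20 °C
Reagents that add atoms: none
Why: Fluoride cleavage of the silyl ether under buffered, non-basic conditions frees the C7 hydroxyl while acetate, lactone and ketal should survive.

**Step 14**
Reactants: 21 heptanal; 22 methyl propiolate
Product: 24 methyl (R)-4-hydroxydec-2-ynoate, via zinc alkynylide 23 (not isolated)
Conditions: Me2Zn, ProPhenol ligand (cat.; the enantiomer that gives the 4R carbinol), Ph3PO (cat.), toluene, 4 °C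
Reagents that add atoms: none
Why: Zinc–ProPhenol-catalysed asymmetric alkynylation, in which methylzinc alkynylide 23 adds to the aldehyde inside the chiral dinuclear zinc pocket, setting C4'.

**Step 15**
Reactants: 24
Product: 25 methyl (R)-4-[(triethylsilyl)oxy]dec-2-ynoate
Conditions: TESCl, imidazole, CH2Cl2, 0 °C
Reagents that add atoms: chlorotriethylsilane, CC[Si](Cl)(CC)CC
Why: Standard silylation gives an ether that masks the hydroxyl during acid activation and is cleaved by the same mild acid as the ketal in step 18.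

**Step 16**
Reactants: 25
Product: 26 (R)-4-[(triethylsilyl)oxy]dec-2-ynoic acid
Conditions: LiOH, THF–H2O, 0 °C; then cold dilute HCl to pH 4
Reagents that add atoms: lithium hydroxide, [Li+].[OH-]
Why: Ester saponification at low temperature; the alkyne geometry prevents lactonisation and the propargylic stereocentre is not epimerisable under these conditions.

**Step 17**
Reactants: 20; 26
Product: 27 7-O-[(R)-4-(triethylsilyloxy)dec-2-ynoyl] ester of 20 (2R,3R,4R,5S,6R,7R,8S; 4'R)
Conditions: DCC, DMAP (cat.), CH2Cl2, −20 to 0 °C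
Reagents that add atoms: none
Why: Carbodiimide (Steglich) esterification of the hindered C7 alcohol with a sterically slim ynoic acid; no other free hydroxyl competes and the alkyne cannot isomerise.

**Step 18**
Reactants: 27
Product: 28 (2R,3R,4R,5S,6S,7R,8S)-3-acetoxy-4,5-dihydroxy-2,4,6,8-tetramethyl-7-{[(R)-4-hydroxydec-2-ynoyl]oxy}octan-8-olide
Conditions: AcOH–THF–H2O (3:1:1), 25–35 °C
Reagents that add atoms: none
Why: Mild aqueous acid hydrolysis removes the strained trans-fused ketal and the triethylsilyl ether in one operation, while the alkyne still blocks butenolide formation and no base is present to promote acyl migration or translactonisation.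

**Step 19**
Reactants: 28
Product: 29 target CNP0240788.3
Conditions: H2 (1 atm), Lindlar catalyst (Pd/CaCO3, Pb(OAc)2-poisoned), quinoline, EtOAc, 20 °C
Reagents that add atoms: none
Why: Lindlar semihydrogenation adds hydrogen syn on the poisoned palladium surface to give the (Z)-enoate under neutral conditions, so the target is released without acid or base.

**Compound list**
1 | pentan-3-one | CCC(=O)CC | starting material
2 | 2-methylprop-2-enal (methacrolein) | CC(=C)C=O | starting material
3 | (Z)-pent-2-en-3-yl diisopinocampheylborinate (Z-enol borinate) | C/C=C(/CC)OB([C@@H]1C[C@@H]2C[C@H]([C@H]1C)C2(C)C)[C@@H]1C[C@@H]2C[C@H]([C@H]1C)C2(C)C | intermediate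
4 | diisopinocampheylboron aldolate of 5 | CCC(=O)[C@@H](C)[C@H](OB([C@@H]1C[C@@H]2C[C@H]([C@H]1C)C2(C)C)[C@@H]1C[C@@H]2C[C@H]([C@H]1C)C2(C)C)C(C)=C | intermediate
5 | (4S,5S)-5-hydroxy-4,6-dimethylhept-6-en-3-one | CCC(=O)[C@@H](C)[C@H](O)C(C)=C | intermediate
6 | (4S,5S)-5-[(tert-butyldimethylsilyl)oxy]-4,6-dimethylhept-6-en-3-one | CCC(=O)[C@@H](C)[C@H](O[Si](C)(C)C(C)(C)C)C(C)=C | intermediate
7 | (4S,5R,6S)-7-(1,3,2-benzodioxaborol-2-yl)-5-[(tert-butyldimethylsilyl)oxy]-4,6-dimethylheptan-3-one | CCC(=O)[C@@H](C)[C@H](O[Si](C)(C)C(C)(C)C)[C@@H](C)CB1Oc2ccccc2O1 | intermediate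
8 | (4S,5R,6S)-5-[(tert-butyldimethylsilyl)oxy]-7-hydroxy-4,6-dimethylheptan-3-one | CCC(=O)[C@@H](C)[C@H](O[Si](C)(C)C(C)(C)C)[C@@H](C)CO | intermediate
9 | (2R,3R,4S)-3-[(tert-butyldimethylsilyl)oxy]-2,4-dimethyl-5-oxoheptanal | CCC(=O)[C@@H](C)[C@H](O[Si](C)(C)C(C)(C)C)[C@@H](C)C=O | intermediate
10 | (4S,5R,6S)-5-[(tert-butyldimethylsilyl)oxy]-4,6-dimethyloct-7-en-3-one | CCC(=O)[C@@H](C)[C@H](O[Si](C)(C)C(C)(C)C)[C@@H](C)C=C | intermediate
11 | trichlorotitanium (Z)-enolate of 10 | C/C=C(/[C@@H](C)[C@H](O[Si](C)(C)C(C)(C)C)[C@@H](C)C=C)O[Ti](Cl)(Cl)Cl | intermediate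
12 | (3R,4R,6S,7R,8S)-7-[(tert-butyldimethylsilyl)oxy]-3-hydroxy-2,4,6,8-tetramethyldeca-1,9-dien-5-one | C=C[C@H](C)[C@@H](O[Si](C)(C)C(C)(C)C)[C@H](C)C(=O)[C@H](C)[C@@H](O)C(C)=C | intermediate
13 | (2R,3R,4Z,6S,7R,8S)-7-[(tert-butyldimethylsilyl)oxy]-3-hydroxy-2,4,6,8-tetramethylcyclooct-4-en-1-one | CC(C)(C)[Si](C)(C)O[C@@H]1[C@@H](C)/C=C(C)\[C@H](O)[C@@H](C)C(=O)[C@H]1C | intermediate
14 | (2R,3R,4R,5S,6S,7R,8S)-7-[(tert-butyldimethylsilyl)oxy]-4,5-epoxy-3-hydroxy-2,4,6,8-tetramethylcyclooctan-1-one | CC(C)(C)[Si](C)(C)O[C@@H]1[C@@H](C)[C@H](O2)[C@@]2(C)[C@H](O)[C@@H](C)C(=O)[C@H]1C | intermediate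
15 | (2R,3R,4S,5S,6S,7R,8S)-3-acetoxy-7-[(tert-butyldimethylsilyl)oxy]-4,5-epoxy-2,4,6,8-tetramethylcyclooctan-1-one | CC(C)(C)[Si](C)(C)O[C@@H]1[C@@H](C)[C@H](O2)[C@@]2(C)[C@H](OC(C)=O)[C@@H](C)C(=O)[C@H]1C | intermediate
16 | (2R,3R,4R,5S,6S,7R,8S)-3-acetoxy-7-[(tert-butyldimethylsilyl)oxy]-4,5-dihydroxy-2,4,6,8-tetramethylcyclooctan-1-one | CC(C)(C)[Si](C)(C)O[C@@H]1[C@@H](C)[C@H](O)[C@@](C)(O)[C@H](OC(C)=O)[C@@H](C)C(=O)[C@H]1C | intermediate
17 | 4,5-O-isopropylidene derivative of 16 (2R,3R,4R,5S,6S,7R,8S) | CC(C)(C)[Si](C)(C)O[C@@H]1[C@@H](C)[C@H](OC2(C)C)[C@@](C)(O2)[C@H](OC(C)=O)[C@@H](C)C(=O)[C@H]1C | intermediate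
18 | Criegee adduct of 17 (1-hydroxy-1-trifluoroacetylperoxy) | CC(C)(C)[Si](C)(C)O[C@@H]1[C@@H](C)[C@H](OC2(C)C)[C@@](C)(O2)[C@H](OC(C)=O)[C@@H](C)C(O)(OOC(=O)C(F)(F)F)[C@H]1C | intermediate
19 | (2R,3R,4R,5S,6S,7R,8S)-3-acetoxy-7-[(tert-butyldimethylsilyl)oxy]-4,5-(isopropylidenedioxy)-2,4,6,8-tetramethyloctan-8-olide | CC(C)(C)[Si](C)(C)O[C@@H]1[C@@H](C)[C@H](OC2(C)C)[C@@](C)(O2)[C@H](OC(C)=O)[C@@H](C)C(=O)O[C@H]1C | intermediate
20 | (2R,3R,4R,5S,6R,7R,8S)-3-acetoxy-7-hydroxy-4,5-(isopropylidenedioxy)-2,4,6,8-tetramethyloctan-8-olide | O[C@@H]1[C@@H](C)[C@H](OC2(C)C)[C@@](C)(O2)[C@H](OC(C)=O)[C@@H](C)C(=O)O[C@H]1C | intermediate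
21 | heptanal | CCCCCCC=O | starting material
22 | methyl propiolate | C#CC(=O)OC | starting material
23 | methyl 3-(methylzincio)propiolate (zinc alkynylide) | COC(=O)C#C[Zn]C | intermediate
24 | methyl (R)-4-hydroxydec-2-ynoate | CCCCCC[C@@H](O)C#CC(=O)OC | intermediate
25 | methyl (R)-4-[(triethylsilyl)oxy]dec-2-ynoate | CCCCCC[C@@H](O[Si](CC)(CC)CC)C#CC(=O)OC | intermediate
26 | (R)-4-[(triethylsilyl)oxy]dec-2-ynoic acid | CCCCCC[C@@H](O[Si](CC)(CC)CC)C#CC(=O)O | intermediate
27 | 7-O-[(R)-4-(triethylsilyloxy)dec-2-ynoyl] ester of 20 | CCCCCC[C@@H](O[Si](CC)(CC)CC)C#CC(=O)O[C@@H]1[C@@H](C)[C@H](OC2(C)C)[C@@](C)(O2)[C@H](OC(C)=O)[C@@H](C)C(=O)O[C@H]1C | intermediate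
28 | (2R,3R,4R,5S,6S,7R,8S)-3-acetoxy-4,5-dihydroxy-2,4,6,8-tetramethyl-7-{[(R)-4-hydroxydec-2-ynoyl]oxy}octan-8-olide | CCCCCC[C@@H](O)C#CC(=O)O[C@@H]1[C@@H](C)[C@H](O)[C@@](C)(O)[C@H](OC(C)=O)[C@@H](C)C(=O)O[C@H]1C | intermediate
29 | CNP0240788.3, the (2'Z,4'R)-4'-hydroxydec-2'-enoate (2R,3R,4R,5S,6S,7R,8S) | CCCCCC[C@@H](O)/C=C\C(=O)O[C@@H]1[C@@H](C)[C@H](O)[C@@](C)(O)[C@H](OC(C)=O)[C@@H](C)C(=O)O[C@H]1C | target

**Step count**
Total: 19 steps. Longest linear sequence: 16 steps (steps 1–13 and 17–19).

**Steps most likely to fail**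

1. Step 12. Competing migration of C2 (too little electronic difference between the two secondary α-carbons) would give the regioisomeric lactone, and addition to the hindered carbonyl may be slow. The fallback sets out from 10 and comes back at 19; it inserts the oxygen before the ring exists, where the competition is secondary alkyl against ethyl. Baeyer–Villiger oxidation of 10 (mCPBA, NaHCO3) should give (2S,3R,4S)-3-[(tert-butyldimethylsilyl)oxy]-4-methylhex-5-en-2-yl propanoate F1. A syn-selective boron-mediated ester aldol with methacrolein (Bu2BOTf, iPr2NEt; the two syn diastereomers separated) gives the (2R,3R)-3-hydroxy-2,4-dimethylpent-4-enoate ester F2. Ring-closing metathesis then closes the nine-membered ring at C4=C5 to give the unsaturated hydroxy lactone F3. Hydroxyl-directed epoxidation gives the epoxy alcohol lactone F4, acetylation the epoxy acetate lactone F5, and cold buffered hydrolysis (to limit participation of the lactone carbonyl) the diol lactone F6; ketalisation as in step 11 returns to 19.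

2. Step 7. Oligomerisation by cross metathesis, or failure of the catalyst to engage the hindered isopropenyl group, would prevent closure of the eight-membered ring. The fallback sets out from 10 and comes back at 13; it uses relay ring-closing metathesis. The titanium aldol of step 6 is run with (E)-2-methylocta-2,7-dienal F7 (from hex-5-enal and 2-(triphenylphosphoranylidene)propanal) to give the relay trienone (6E,8R,9R,11S,12R,13S)-12-[(tert-butyldimethylsilyl)oxy]-8-hydroxy-7,9,11,13-tetramethylpentadeca-1,6,14-trien-10-one F8. Ruthenium loads at the unhindered terminal alkene, extrudes cyclopentene and is thereby placed on C4, from where closure onto the C5 vinyl group gives 13.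

3. Step 10. Opening at the wrong epoxide carbon (C5), a hydride shift to a ketone, or transannular capture would spoil the C4/C5 diol. The fallback sets out from 15 and comes back at 16; it forms the C4–O bond by a radical path instead of a cationic one. Cp2TiCl (trivalent titanium, from Cp2TiCl2 and Mn) opens the epoxide homolytically to the tertiary C4 radical, which loses a methyl hydrogen to give the exocyclic allylic alcohol (2R,3R,5S,6S,7R,8S)-3-acetoxy-7-[(tert-butyldimethylsilyl)oxy]-5-hydroxy-2,6,8-trimethyl-4-methylidenecyclooctan-1-one F9 with the C5 oxygen unchanged. Mukaiyama hydration (Co(acac)2, PhSiH3, O2) then installs the tertiary C4 hydroxyl, oxygen being captured on the face anti to the flanking C3 and C5 oxygens, to give 16.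

**Further compounds**
F1 | step 12 | (2S,3R,4S)-3-[(tert-butyldimethylsilyl)oxy]-4-methylhex-5-en-2-yl propanoate | CCC(=O)O[C@@H](C)[C@H](O[Si](C)(C)C(C)(C)C)[C@@H](C)C=C
F2 | step 12 | (2S,3R,4S)-3-[(tert-butyldimethylsilyl)oxy]-4-methylhex-5-en-2-yl (2R,3R)-3-hydroxy-2,4-dimethylpent-4-enoate | C=C[C@H](C)[C@@H](O[Si](C)(C)C(C)(C)C)[C@H](C)OC(=O)[C@H](C)[C@@H](O)C(C)=C
F3 | step 12 | (2R,3R,4Z,6S,7R,8S)-7-[(tert-butyldimethylsilyl)oxy]-3-hydroxy-2,4,6,8-tetramethyloct-4-en-8-olide | CC(C)(C)[Si](C)(C)O[C@@H]1[C@@H](C)/C=C(C)\[C@H](O)[C@@H](C)C(=O)O[C@H]1C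
F4 | step 12 | (2R,3R,4R,5S,6S,7R,8S)-7-[(tert-butyldimethylsilyl)oxy]-4,5-epoxy-3-hydroxy-2,4,6,8-tetramethyloctan-8-olide | CC(C)(C)[Si](C)(C)O[C@@H]1[C@@H](C)[C@H](O2)[C@@]2(C)[C@H](O)[C@@H](C)C(=O)O[C@H]1C
F5 | step 12 | (2R,3R,4S,5S,6S,7R,8S)-3-acetoxy-7-[(tert-butyldimethylsilyl)oxy]-4,5-epoxy-2,4,6,8-tetramethyloctan-8-olide | CC(C)(C)[Si](C)(C)O[C@@H]1[C@@H](C)[C@H](O2)[C@@]2(C)[C@H](OC(C)=O)[C@@H](C)C(=O)O[C@H]1C
F6 | step 12 | (2R,3R,4R,5S,6S,7R,8S)-3-acetoxy-7-[(tert-butyldimethylsilyl)oxy]-4,5-dihydroxy-2,4,6,8-tetramethyloctan-8-olide | CC(C)(C)[Si](C)(C)O[C@@H]1[C@@H](C)[C@H](O)[C@@](C)(O)[C@H](OC(C)=O)[C@@H](C)C(=O)O[C@H]1C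
F7 | step 7 | (E)-2-methylocta-2,7-dienal | C=CCCC/C=C(\C)C=O
F8 | step 7 | (6E,8R,9R,11S,12R,13S)-12-[(tert-butyldimethylsilyl)oxy]-8-hydroxy-7,9,11,13-tetramethylpentadeca-1,6,14-trien-10-one | C=C[C@H](C)[C@@H](O[Si](C)(C)C(C)(C)C)[C@H](C)C(=O)[C@H](C)[C@@H](O)/C(C)=C/CCCC=C
F9 | step 10 | (2R,3R,5S,6S,7R,8S)-3-acetoxy-7-[(tert-butyldimethylsilyl)oxy]-5-hydroxy-2,6,8-trimethyl-4-methylidenecyclooctan-1-one | CC(C)(C)[Si](C)(C)O[C@@H]1[C@@H](C)[C@H](O)C(=C)[C@H](OC(C)=O)[C@@H](C)C(=O)[C@H]1C
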